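**Retrosynthetic overview**
- The target comes from a tetra-O-benzyl (2S)-flavanone–flavone by neutral hydrogenolysis. The (2S) centre is secured by asymmetric transfer hydrogenation, run as a kinetic resolution of the racemic flavanone.
- The flavanone ring C is formed last, by oxa-Michael closure of a 2'-hydroxychalcone. That chalcone comes from the key intermolecular aldol between the ring A acetophenone and a flavone-bearing benzaldehyde.
- The flavone pyranone ring is formed first, by Claisen–Schmidt condensation of 2-hydroxy-4,6-dibenzyloxyacetophenone with a mono-masked diaryl ether dialdehyde, then I2/DMSO oxidative cyclisation.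
- The diaryl ether comes from SNAr of 4-fluorobenzaldehyde with acetal-masked 4-O-benzylprotocatechualdehyde.
- Order of construction: diaryl ether, then flavone ring, then flavanone ring, then resolution, then deprotection.

Assumption: the stereocentre in the SMILES reads as (2S), and commercial phloroacetophenone monohydrate is dried before use.

**Route**

Step 1
Reactants: 1 3,4-dihydroxybenzaldehyde
Product: 2 4-(benzyloxy)-3-hydroxybenzaldehyde
Conditions: BnBr (1.05 equiv), NaHCO3 (1.5 equiv), NaI (0.2 equiv), DMF, 40 °C, 20 h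
Reagents that add atoms: benzyl bromide, BrCc1ccccc1
Why: Williamson etherification in which the weak base ionises only the more acidic 4-OH (para to the formyl group), so mono-4-O-benzylation prevails.

Step 2
Reactants: 2 4-(benzyloxy)-3-hydroxybenzaldehyde
Product: 3 2-(benzyloxy)-5-(1,3-dioxolan-2-yl)phenol
Conditions: HOCH2CH2OH (5 equiv), p-TsOH·H2O (2 mol %), toluene, Dean–Stark reflux; Et3N quench
Reagents that add atoms: ethylene glycol, OCCO
Why: Acid-catalysed acetalisation driven by azeotropic water removal masks this formyl group, so the two aldehydes of the later diaryl ether are differentiated.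

Step 3
Reactants: 3 2-(benzyloxy)-5-(1,3-dioxolan-2-yl)phenol; 4 4-fluorobenzaldehyde
Product: 5 4-[2-(benzyloxy)-5-(1,3-dioxolan-2-yl)phenoxy]benzaldehyde
Conditions: K2CO3 (2 equiv), DMF, 120 °C, N2, 8 h
Reagents that add atoms: none
Why: Nucleophilic aromatic substitution (addition–elimination) of the fluoride activated by the para-formyl group, under basic conditions that leave the acetal and benzyl ether intact.

Step 4
Reactants: 6 2,4,6-trihydroxyacetophenone
Product: 7 1-[2,4-bis(benzyloxy)-6-hydroxyphenyl]ethanone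
Conditions: BnBr (2.05 equiv), K2CO3 (2.2 equiv), DMF, rt to 50 °C, 12 h
Reagents that add atoms: benzyl bromide, BrCc1ccccc1
Why: Williamson etherification that stops at the bis-ether, because the last OH is strongly hydrogen-bonded to the acetyl carbonyl and is the least nucleophilic.

Step 5
Reactants: 7 1-[2,4-bis(benzyloxy)-6-hydroxyphenyl]ethanone; 5 4-[2-(benzyloxy)-5-(1,3-dioxolan-2-yl)phenoxy]benzaldehyde
Product: 8 (E)-1-[2,4-bis(benzyloxy)-6-hydroxyphenyl]-3-{4-[2-(benzyloxy)-5-(1,3-dioxolan-2-yl)phenoxy]phenyl}prop-2-en-1-one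
Conditions: KOH (50 % aq, 10 equiv), EtOH/THF, rt, 48 h; aq NH4Cl to pH 7
Reagents that add atoms: none
Why: Claisen–Schmidt aldol condensation of a methyl ketone with a non-enolisable aldehyde, where E1cB loss of water gives only the conjugated E-enone and the acetal is base-stable.

Step 6
Reactants: 8 (E)-1-[2,4-bis(benzyloxy)-6-hydroxyphenyl]-3-{4-[2-(benzyloxy)-5-(1,3-dioxolan-2-yl)phenoxy]phenyl}prop-2-en-1-one
Product: 10 4-(benzyloxy)-3-{4-[5,7-bis(benzyloxy)-4-oxo-4H-chromen-2-yl]phenoxy}benzaldehyde, via flavone acetal 9 (not isolated)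
Conditions: I2 (10 mol %), DMSO, 125 °C, 2 h; aq Na2S2O3 work-up; then 2 M HCl, THF, rt, 2 h
Reagents that add atoms: water, O
Why: Iodine/DMSO oxidative cyclisation of a 2'-hydroxychalcone (oxa-Michael closure, iodination, loss of HI, DMSO reoxidising HI) gives the flavone, and the acid hydrolysis brings all acetal, cleaved or not, to the free aldehyde.

Step 7
Reactants: 6 2,4,6-trihydroxyacetophenone
Product: 11 1-(2,6-dihydroxy-4-methoxyphenyl)ethanone
Conditions: Me2SO4 (1.0 equiv), K2CO3 (1.0 equiv), acetone, reflux, 5 h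
Reagents that add atoms: dimethyl sulfate, COS(=O)(=O)OC
Why: Selective Williamson O-methylation, since with one equivalent of base only the unchelated and most acidic 4-OH is ionised and alkylated.

Step 8
Reactants: 11 1-(2,6-dihydroxy-4-methoxyphenyl)ethanone
Product: 12 1-[2-(benzyloxy)-6-hydroxy-4-methoxyphenyl]ethanone
Conditions: BnBr (1.05 equiv), K2CO3 (1.1 equiv), acetone, reflux, 6 h
Reagents that add atoms: benzyl bromide, BrCc1ccccc1
Why: Williamson mono-benzylation of two equivalent phenols, in which the surviving OH becomes tightly chelated to the carbonyl and resists a second alkylation.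

Step 9 (key step)
Reactants: 12 1-[2-(benzyloxy)-6-hydroxy-4-methoxyphenyl]ethanone; 10 4-(benzyloxy)-3-{4-[5,7-bis(benzyloxy)-4-oxo-4H-chromen-2-yl]phenoxy}benzaldehyde
Product: 13 racemic 2-{4-[2-(benzyloxy)-5-{3-[2-(benzyloxy)-6-hydroxy-4-methoxyphenyl]-1-hydroxy-3-oxopropyl}phenoxy]phenyl}-5,7-bis(benzyloxy)-4H-chromen-4-one
Conditions: 12 (1.3 equiv), LiN(iPr)2 (commercial solution, 2.6 equiv), THF, −78 to −20 °C, 1 h; recool to −78 °C, add 10 in THF, 1 h; AcOH quench at −78 °C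
Reagents that add atoms: none
Why: Directed intermolecular aldol addition of the dilithio phenoxide–enolate, with no free amide base left, to the aldehyde, which at −78 °C is far more electrophilic than the vinylogous-ester pyranone; the carbinol centre forms racemic and is erased in step 10.

Step 10
Reactants: 13 racemic aldol adduct
Product: 15 racemic 5-(benzyloxy)-2-[4-(benzyloxy)-3-{4-[5,7-bis(benzyloxy)-4-oxo-4H-chromen-2-yl]phenoxy}phenyl]-7-methoxychroman-4-one, via chalcone 14 (not isolated)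
Conditions: p-TsOH·H2O (10 mol %), toluene, 70 °C, 1 h; evaporate; NaOAc (10 equiv), EtOH/THF, reflux, 24 h; recovered chalcone is resubmitted
Reagents that add atoms: none
Why: Acid-catalysed dehydration of the p-alkoxybenzylic carbinol gives the E-chalcone, and acetate-catalysed intramolecular oxa-Michael addition of the 2'-OH closes ring C, which the 6'-benzyloxy group favours; C2 is formed as a racemate.

Step 11
Reactants: 15 racemic protected flavanone–flavone
Product: 16 (2S)-5-(benzyloxy)-2-[4-(benzyloxy)-3-{4-[5,7-bis(benzyloxy)-4-oxo-4H-chromen-2-yl]phenoxy}phenyl]-7-methoxychroman-4-one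
Conditions: Cp*RhCl[(R,R)-TsDPEN] (1 mol %), HCO2H/Et3N (5:2), EtOAc, rt, stopped at 52–55 % conversion (chiral HPLC); chromatographic separation of ketone from alcohol
Reagents that add atoms: none
Why: Noyori–Ikariya asymmetric transfer hydrogenation used as a kinetic resolution, in which the (R,R)-catalyst forms a (4R)-carbinol and is matched only with the (2R)-ketone (giving the cis-(2R,4R)-flavan-4-ol), so the (2S)-ketone remains in at least 98 % ee while the flavone carbonyl, a vinylogous ester, is not reduced.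

Step 12
Reactants: 16 (2S)-tetra-O-benzyl flavanone–flavone
Product: 17 (2S)-2-{3-[4-(5,7-dihydroxy-4-oxo-4H-chromen-2-yl)phenoxy]-4-hydroxyphenyl}-5-hydroxy-7-methoxychroman-4-one (target)
Conditions: H2 (1 atm), 10 % Pd/C, THF/MeOH (1:1), rt, 3–6 h (monitored); Celite; Sephadex LH-20 (MeOH), no base
Reagents that add atoms: none
Why: Catalytic hydrogenolysis removes the four aryl benzyl ethers under neutral conditions that spare the methyl ether, the diaryl ether, the flavone double bond and both carbonyls, and the absence of acid or base prevents ring-opening racemisation at C2.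

**Compound list**
1 | 3,4-dihydroxybenzaldehyde | O=Cc1ccc(O)c(O)c1 | starting material
2 | 4-(benzyloxy)-3-hydroxybenzaldehyde | O=Cc1ccc(OCc2ccccc2)c(O)c1 | intermediate
3 | 2-(benzyloxy)-5-(1,3-dioxolan-2-yl)phenol | Oc1cc(C2OCCO2)ccc1OCc1ccccc1 | intermediate
4 | 4-fluorobenzaldehyde | O=Cc1ccc(F)cc1 | starting material
5 | 4-[2-(benzyloxy)-5-(1,3-dioxolan-2-yl)phenoxy]benzaldehyde | O=Cc1ccc(Oc2cc(C3OCCO3)ccc2OCc2ccccc2)cc1 | intermediate
6 | 2,4,6-trihydroxyacetophenone | CC(=O)c1c(O)cc(O)cc1O | starting material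
7 | 1-[2,4-bis(benzyloxy)-6-hydroxyphenyl]ethanone | CC(=O)c1c(O)cc(OCc2ccccc2)cc1OCc1ccccc1 | intermediate
8 | (E)-1-[2,4-bis(benzyloxy)-6-hydroxyphenyl]-3-{4-[2-(benzyloxy)-5-(1,3-dioxolan-2-yl)phenoxy]phenyl}prop-2-en-1-one | O=C(/C=C/c1ccc(Oc2cc(C3OCCO3)ccc2OCc2ccccc2)cc1)c1c(O)cc(OCc2ccccc2)cc1OCc1ccccc1 | intermediate
9 | 5,7-bis(benzyloxy)-2-{4-[2-(benzyloxy)-5-(1,3-dioxolan-2-yl)phenoxy]phenyl}-4H-chromen-4-one (flavone acetal, not isolated) | O=c1cc(-c2ccc(Oc3cc(C4OCCO4)ccc3OCc3ccccc3)cc2)oc2cc(OCc3ccccc3)cc(OCc3ccccc3)c12 | intermediate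
10 | 4-(benzyloxy)-3-{4-[5,7-bis(benzyloxy)-4-oxo-4H-chromen-2-yl]phenoxy}benzaldehyde | O=Cc1ccc(OCc2ccccc2)c(Oc2ccc(-c3cc(=O)c4c(OCc5ccccc5)cc(OCc5ccccc5)cc4o3)cc2)c1 | intermediate
11 | 1-(2,6-dihydroxy-4-methoxyphenyl)ethanone | CC(=O)c1c(O)cc(OC)cc1O | intermediate
12 | 1-[2-(benzyloxy)-6-hydroxy-4-methoxyphenyl]ethanone | CC(=O)c1c(O)cc(OC)cc1OCc1ccccc1 | intermediate
13 | racemic aldol adduct, 2-{4-[2-(benzyloxy)-5-{3-[2-(benzyloxy)-6-hydroxy-4-methoxyphenyl]-1-hydroxy-3-oxopropyl}phenoxy]phenyl}-5,7-bis(benzyloxy)-4H-chromen-4-one | COc1cc(O)c(C(=O)CC(O)c2ccc(OCc3ccccc3)c(Oc3ccc(-c4cc(=O)c5c(OCc6ccccc6)cc(OCc6ccccc6)cc5o4)cc3)c2)c(OCc2ccccc2)c1 | intermediate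
14 | (E)-chalcone, 2-{4-[2-(benzyloxy)-5-{(E)-3-[2-(benzyloxy)-6-hydroxy-4-methoxyphenyl]-3-oxoprop-1-enyl}phenoxy]phenyl}-5,7-bis(benzyloxy)-4H-chromen-4-one (not isolated) | COc1cc(O)c(C(=O)/C=C/c2ccc(OCc3ccccc3)c(Oc3ccc(-c4cc(=O)c5c(OCc6ccccc6)cc(OCc6ccccc6)cc5o4)cc3)c2)c(OCc2ccccc2)c1 | intermediate
15 | racemic 5-(benzyloxy)-2-[4-(benzyloxy)-3-{4-[5,7-bis(benzyloxy)-4-oxo-4H-chromen-2-yl]phenoxy}phenyl]-7-methoxychroman-4-one | COc1cc(OCc2ccccc2)c2c(c1)OC(c1ccc(OCc3ccccc3)c(Oc3ccc(-c4cc(=O)c5c(OCc6ccccc6)cc(OCc6ccccc6)cc5o4)cc3)c1)CC2=O | intermediate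
16 | (2S)-5-(benzyloxy)-2-[4-(benzyloxy)-3-{4-[5,7-bis(benzyloxy)-4-oxo-4H-chromen-2-yl]phenoxy}phenyl]-7-methoxychroman-4-one | COc1cc(OCc2ccccc2)c2c(c1)O[C@H](c1ccc(OCc3ccccc3)c(Oc3ccc(-c4cc(=O)c5c(OCc6ccccc6)cc(OCc6ccccc6)cc5o4)cc3)c1)CC2=O | intermediate
17 | (2S)-2-{3-[4-(5,7-dihydroxy-4-oxo-4H-chromen-2-yl)phenoxy]-4-hydroxyphenyl}-5-hydroxy-7-methoxychroman-4-one | COc1cc(O)c2c(c1)O[C@H](c1ccc(O)c(Oc3ccc(-c4cc(=O)c5c(O)cc(O)cc5o4)cc3)c1)CC2=O | target

**Step count**
Total steps: 12. Longest linear sequence: 9 steps (1, 2, 3, 5, 6, 9, 10, 11, 12).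

**Three steps most likely to fail**

Step 11 (kinetic resolution). The selectivity factor on this large substrate is untested. The peri 5-benzyloxy group may slow the reduction, and a slow attack on the pyranone cannot be excluded.

The fallback is a classical resolution through separable diastereomers. It sets out from 15.
- NaBH4 (THF/MeOH, 0 °C) reduces only the flavanone carbonyl, giving the racemic cis-flavan-4-ol F5.
- Acylation with (1S,4R)-camphanic chloride (Et3N, DMAP, CH2Cl2) gives the (2S,4S)-flavan-4-yl (1S,4R)-camphanate F6 together with the (2R,4R)-flavan-4-yl (1S,4R)-camphanate F7. These are separated by crystallisation and chromatography.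
- F6 is cleaved with LiOH (THF/H2O, rt) to the (2S,4S)-flavan-4-ol F8. This compound cannot racemise, because it has no carbonyl.
- Buffered Dess–Martin oxidation (NaHCO3, CH2Cl2) comes back to the route at 16.

Step 9 (key aldol). The risks are incomplete dianion formation, retro-aldol on warming, and poor solubility of 10 at −78 °C.

The fallback replaces the basic enolate by a neutral nucleophile under Lewis acid activation. It sets out from 12.
- TMSOTf (2.3 equiv) and Et3N (CH2Cl2, 0 °C) give 1-(benzyloxy)-5-methoxy-3-(trimethylsilyloxy)-2-[1-(trimethylsilyloxy)vinyl]benzene F4.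
- F4 is added to 10 in a Mukaiyama aldol addition (BF3·OEt2, 2.5 equiv, CH2Cl2, −78 °C).
- Brief treatment with 1 M HCl/THF strips the silyl groups and comes back to the route at 13.

Step 6 (oxidative cyclisation). Hot HI may cleave the peri 5-O-benzyl ether, and the acetal is scrambled.

The fallback reaches the flavone oxidation level without any oxidant and bypasses steps 5 and 6. It sets out from 5 together with 7.
- Ag2O in aq NaOH/THF (rt, acetal untouched) oxidises 5 to 4-[2-(benzyloxy)-5-(1,3-dioxolan-2-yl)phenoxy]benzoic acid F1.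
- EDC·HCl and DMAP (CH2Cl2) esterify the phenol of 7, giving 2-acetyl-3,5-bis(benzyloxy)phenyl 4-[2-(benzyloxy)-5-(1,3-dioxolan-2-yl)phenoxy]benzoate F2.
- Baker–Venkataraman rearrangement (KOH, pyridine, 50 °C), an intramolecular Claisen condensation, gives 1-[2,4-bis(benzyloxy)-6-hydroxyphenyl]-3-{4-[2-(benzyloxy)-5-(1,3-dioxolan-2-yl)phenoxy]phenyl}propane-1,3-dione F3.
- p-TsOH·H2O (toluene, 90 °C) followed by 2 M HCl/THF cyclodehydrates F3 and frees the aldehyde, coming back to the route at 10.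

**Further compounds**
F1 | step 6 | 4-[2-(benzyloxy)-5-(1,3-dioxolan-2-yl)phenoxy]benzoic acid | O=C(O)c1ccc(Oc2cc(C3OCCO3)ccc2OCc2ccccc2)cc1
F2 | step 6 | 2-acetyl-3,5-bis(benzyloxy)phenyl 4-[2-(benzyloxy)-5-(1,3-dioxolan-2-yl)phenoxy]benzoate | CC(=O)c1c(OC(=O)c2ccc(Oc3cc(C4OCCO4)ccc3OCc3ccccc3)cc2)cc(OCc2ccccc2)cc1OCc1ccccc1
F3 | step 6 | 1-[2,4-bis(benzyloxy)-6-hydroxyphenyl]-3-{4-[2-(benzyloxy)-5-(1,3-dioxolan-2-yl)phenoxy]phenyl}propane-1,3-dione | O=C(CC(=O)c1ccc(Oc2cc(C3OCCO3)ccc2OCc2ccccc2)cc1)c1c(O)cc(OCc2ccccc2)cc1OCc1ccccc1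
F4 | step 9 | 1-(benzyloxy)-5-methoxy-3-(trimethylsilyloxy)-2-[1-(trimethylsilyloxy)vinyl]benzene | C=C(O[Si](C)(C)C)c1c(O[Si](C)(C)C)cc(OC)cc1OCc1ccccc1
F5 | step 11 | racemic cis-flavan-4-ol (4-carbinol of 15, both cis enantiomers, drawn flat) | COc1cc(OCc2ccccc2)c2c(c1)OC(c1ccc(OCc3ccccc3)c(Oc3ccc(-c4cc(=O)c5c(OCc6ccccc6)cc(OCc6ccccc6)cc5o4)cc3)c1)CC2O
F6 | step 11 | (2S,4S)-flavan-4-yl (1S,4R)-camphanate | COc1cc(OCc2ccccc2)c2c(c1)O[C@H](c1ccc(OCc3ccccc3)c(Oc3ccc(-c4cc(=O)c5c(OCc6ccccc6)cc(OCc6ccccc6)cc5o4)cc3)c1)C[C@@H]2OC(=O)[C@@]12CC[C@@](C)(C(=O)O1)C2(C)C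
F7 | step 11 | (2R,4R)-flavan-4-yl (1S,4R)-camphanate | COc1cc(OCc2ccccc2)c2c(c1)O[C@@H](c1ccc(OCc3ccccc3)c(Oc3ccc(-c4cc(=O)c5c(OCc6ccccc6)cc(OCc6ccccc6)cc5o4)cc3)c1)C[C@H]2OC(=O)[C@@]12CC[C@@](C)(C(=O)O1)C2(C)C
F8 | step 11 | (2S,4S)-flavan-4-ol | COc1cc(OCc2ccccc2)c2c(c1)O[C@H](c1ccc(OCc3ccccc3)c(Oc3ccc(-c4cc(=O)c5c(OCc6ccccc6)cc(OCc6ccccc6)cc5o4)cc3)c1)C[C@@H]2O
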